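Early readings are too thin to reckon from: at 0.667 h the south run shows 4% of left-handed product and 0% of right-handed product against a scatter of 2 percentage points, so we count from its later readings.

| setting | south | north | flask |
|---|---|---|---|
| left-handed substrate | 0.050 M | 0.050 M | 0.050 M |
| right-handed substrate | 0.050 M | 0.050 M | 0.050 M |
| reagent | 0.15 M | 0.15 M | 0.150 M |
| free catalyst | 3.1 mM | 4.8 mM | 2.2 mM |
| racemization catalyst | 1 mM | 1 mM | 1.0 mM |
| added ligand | 1.2 mM | 1.2 mM | 1.2 mM |
| remark | run made earlier | run made earlier |  |
| time |  |  | 8.0 h |

- south (time / h: left-handed product / %, right-handed product / %, left-handed substrate / %): 0.667: 4, 0, 47; 1.50: 10, 4, 43; 3.00: 14, 7, 41; 5.00: 19, 7, 39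
- north (time / h: left-handed product / %, right-handed product / %, left-handed substrate / %): 0.667: 9, 2, 45; 1.50: 13, 3, 38; 3.00: 19, 7, 39; 5.00: 25, 8, 32

(scatter of a reading: 2 percentage points)

1. excess of left-handed product over right-handed product in the product at 50 min
2. excess of left-handed product over right-handed product in the product at 8.0 h
3. part of the left-handed substrate and right-handed substrate charged together that has reacted at 8.0 h

- free catalyst is single-handed; left-handed substrate and right-handed substrate are mirror images of each other, charged as a racemate, each of them at the stated concentration
- steps that have been proposed: left-handed substrate + racemization catalyst <-> right-handed substrate + racemization catalyst; reagent + free catalyst + right-handed substrate -> free catalyst + right-handed product; free catalyst + added ligand <-> idle complex; reagent + free catalyst + left-handed substrate -> free catalyst + left-handed product; reagent <-> dormant form; 2 reagent -> self-condensation product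
- an excess is the difference of the two amounts in percent of their sum
- an excess is below zero if the other one leads

The bench rule says that, with the other charges and the time held, conversion scales with the catalyst charged. We count in lifetimes, the natural logarithm of substrate charged over substrate unreacted, as for a pseudo-first-order loss of substrate, and we assume the reagent follows the same course in each flask. The south run stands at 0.236 lifetimes at 3.00 h and 0.301 at 5.00 h. Carrying that last slope forward gives 0.399 by 8.0 h, though the readings are flattening. By this rule the charge ratio of 0.710 then puts the flask at an estimated 24.7% reacted.

But with these charges we stop trusting the rule, since the added ligand is a large part of the catalyst: ligand over charge is 0.387 in the south run and 0.545 in the flask. Taking the ligand as bound one to one, working catalyst is charge minus ligand: 1.90 mM in the south run, 1.00 mM in the flask. The figure carried forward from the south readings then gives 0.210 mM⁻¹, our lifetimes by 8.0 h per millimolar of working catalyst, an estimate that carries the scatter of those readings. For the flask that means 0.210 lifetimes, so we commit to 18.9% reacted.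

The forecast, made from the same runs, gives an excess of 52% at 50 min and 50% at 8.0 h, with 22% reacted, and adds “Tight ligand binding would lower this”. Its conversion stands above ours; on the excess we reckon nothing of our own.

The simulated flask gives 37.5%, 37.6% and 21.4%, so the excess falls below the forecast while the conversion lies close to it.

    left-handed substrate + racemization catalyst ⇌ right-handed substrate + racemization catalyst, rate k1*[racemization catalyst]*[left-handed substrate] forward; the back reaction follows from the equilibrium constant (k = 0.306 L mol⁻¹ s⁻¹)
    reagent + free catalyst + right-handed substrate → free catalyst + right-handed product (k = 0.0543 L² mol⁻² s⁻¹)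
    free catalyst + added ligand ⇌ idle complex (K = 4500 L mol⁻¹, k = 0.255 L mol⁻¹ s⁻¹)
    reagent + free catalyst + left-handed substrate → free catalyst + left-handed product (k = 0.121 L² mol⁻² s⁻¹)
    reagent ⇌ dormant form (K = 0.260, k = 9.11 × 10⁻⁵ s⁻¹)
    2 reagent → self-condensation product (k = 1.97 × 10⁻⁴ L mol⁻¹ s⁻¹)

Part of why the flask stands at 21.4% at 8.0 h is the idle complex together with the time given: without the ligand step it reaches 32.2% at that time, and with the ligand step at ten times the time 46.2%. Free catalyst in the flask stands at 1.19 mM at 8.00 h, above our working figure, and our count put on that amount gives 22.1%. In a neighbouring flask, the same but charged with 0.0055 M of free catalyst, our working catalyst is 4.30 mM, so the count gives 0.903 lifetimes and 59.5% reacted. That neighbouring flask computes to 50.5%, less than the count.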